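**Assumptions and notation**

- Assumption: (R)-TRIP is taken to direct Re-face addition to the aryl aldehyde, as it does with simple allyl- and crotyl-Bpin; if the sense is reversed for boronate 10, (S)-TRIP is used instead.
- Assumption: compounds 1, 2, 4, 5, 7, 9, 12 and (R)-TRIP are purchased.
- Lignan locants used below: the target ring is O–C7′–C8′–C8–C9; C9′ is the CH2OH carbon; C7 is the side-chain carbinol carbon.

**Retrosynthetic overview**

1. Target 16 ⇐ hydride opening of the cis-fused furofuranone 15. The lactone C9′(=O)–O–C7 carries the C7 configuration, and the bicycle enforces the 3,4-cis relationship on the tetrahydrofuran.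
2. 15 ⇐ acid-catalysed closure of the C9–OH onto the benzylic carbon of (E)-arylidene lactone 14 (tetrahydrofuran ring, formed second; sets C7′ and C8′).
3. 14 ⇐ Heck arylation of the cis α-methylene-γ-butyrolactone 11 with 4-iodo-2-methoxyphenol.
4. 11 ⇐ proposed new step: chiral phosphoric acid-catalysed syn-selective 2-(alkoxycarbonyl)allylboration/lactonisation of O-pivaloylvanillin 3 with boronate 10 (lactone ring, formed first; sets C7 and C8).
5. 10 ⇐ Morita–Baylis–Hillman adduct of methyl acrylate and TBSOCH2CHO.

**Route**

Step 1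
Reactants: 1 vanillin; 2 pivaloyl chloride
Product: 3 4-formyl-2-methoxyphenyl pivalate
Conditions: PivCl, Et3N, DMAP (cat.), CH2Cl2, 0 °C → rt
Reagents that add atoms: pivaloyl chloride, CC(C)(C)C(=O)Cl
Why: Routine phenol O-acylation (nucleophilic acyl substitution); the pivalate survives every step until the final hydride reduction and deactivates this ring so its benzylic C–O bond (future C7) does not ionise in the later acid steps; no stereocentre.

Step 2
Reactants: 4 methyl acrylate; 5 (tert-butyldimethylsilyloxy)acetaldehyde
Product: 6 methyl 4-[(tert-butyldimethylsilyl)oxy]-3-hydroxy-2-methylidenebutanoate (racemic)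
Conditions: DABCO (0.5 equiv), methyl acrylate (3 equiv), neat, rt, 48 h
Reagents that add atoms: methyl acrylate, C=CC(=O)OC
Why: Morita–Baylis–Hillman reaction of an activated α-alkoxy aldehyde; the racemic carbinol centre is destroyed in step 4.

Step 3
Reactants: 6; 7 acetic anhydride
Product: 8 methyl 3-acetoxy-4-[(tert-butyldimethylsilyl)oxy]-2-methylidenebutanoate (racemic)
Conditions: Ac2O, pyridine, DMAP (cat.), CH2Cl2, 0 °C
Reagents that add atoms: acetic anhydride, CC(=O)OC(C)=O
Why: Standard acetylation to install the allylic leaving group; silyl ether and ester are unaffected.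

Step 4
Reactants: 8; 9 bis(pinacolato)diboron
Product: 10 methyl (2E)-4-[(tert-butyldimethylsilyl)oxy]-2-[(4,4,5,5-tetramethyl-1,3,2-dioxaborolan-2-yl)methyl]but-2-enoate (CH2OTBS cis to CH2Bpin, trans to CO2Me)
Conditions: B2pin2, Pd2(dba)3 (3 mol %), PhMe, 50 °C
Reagents that add atoms: bis(pinacolato)diboron, CC1(C)OB(OC1(C)C)B1OC(C)(C)C(C)(C)O1
Why: Pd-catalysed allylic borylation of a Baylis–Hillman acetate (π-allyl-Pd, overall SN2′) gives the conjugated primary allylboronate with the ester trans to the γ-substituent, the usual outcome for acrylate-derived MBH acetates; geometry to be confirmed by NOE.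

Step 5
Reactants: 3; 10
Product: 11 (4R,5R)-4-{[(tert-butyldimethylsilyl)oxy]methyl}-5-[3-methoxy-4-(pivaloyloxy)phenyl]-3-methylidenedihydrofuran-2(3H)-one (4,5-cis)
Conditions: (R)-TRIP (10 mol %), 4 Å MS, PhMe, rt, 72 h; then PPTS (20 mol %), 50 °C
Reagents that add atoms: allylboronate 10, COC(=O)/C(CB1OC(C)(C)C(C)(C)O1)=C/CO[Si](C)(C)C(C)(C)C (Bpin and OMe are lost)
Why: Proposed new method: chiral phosphoric acid-catalysed syn-selective 2-(methoxycarbonyl)allylboration/lactonisation. The acid H-bonds to a boronate oxygen (with P=O···H–C(formyl) contact) and accelerates a closed Zimmerman–Traxler chair with the aryl group equatorial and the CH2OTBS group (cis to CH2B) pseudo-axial, so the C7–C8 bond forms syn while the 3,3′-aryl pocket selects the aldehyde Re face (7R, hence 8R); the resulting alkoxide/alcohol then closes on the methyl ester by acyl substitution with retention, giving the cis lactone. The uncatalysed background of this ester-deactivated boronate is slow at rt, and the pivalate-deactivated ring suppresses SN1 scrambling at C7. Closest known reaction types: phosphoric acid-catalysed allyl-/crotylboration of aryl aldehydes with pinacol boronates, and racemic thermal or Lewis/Brønsted acid-promoted 2-alkoxycarbonylallylboration–lactonisation.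

Step 6
Reactants: 11; 12 4-iodo-2-methoxyphenol
Product: 13 (3E,4R,5R)-4-{[(tert-butyldimethylsilyl)oxy]methyl}-3-(4-hydroxy-3-methoxybenzylidene)-5-[3-methoxy-4-(pivaloyloxy)phenyl]dihydrofuran-2(3H)-one
Conditions: Pd(OAc)2 (5 mol %), P(o-tol)3 (10 mol %), Et3N, DMF, 80 °C
Reagents that add atoms: 4-iodo-2-methoxyphenol, COc1cc(I)ccc1O
Why: Mizoroki–Heck arylation of an α-methylene-γ-butyrolactone; aryl-Pd adds to the terminal CH2 and β-hydride elimination of a benzylic hydrogen gives the conjugated (E)-arylidene lactone; C4 and C5 are not touched, and pivalate and TBS ether tolerate Et3N.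

Step 7
Reactants: 13
Product: 14 (3E,4R,5R)-3-(4-hydroxy-3-methoxybenzylidene)-4-(hydroxymethyl)-5-[3-methoxy-4-(pivaloyloxy)phenyl]dihydrofuran-2(3H)-one
Conditions: HF·pyridine, THF–pyridine, 0 °C → rt (crude used directly)
Reagents that add atoms: none
Why: Buffered fluoride cleavage of the primary TBS ether; weakly acidic, non-basic conditions leave the pivalate, lactone and stereocentres intact and avoid alkoxide-driven translactonisation.

Step 8
Reactants: 14
Product: 15 (3R,3aR,6S,6aS)-6-(4-hydroxy-3-methoxyphenyl)-3-[3-methoxy-4-(pivaloyloxy)phenyl]tetrahydro-1H,3H-furo[3,4-c]furan-1-one (cis-fused; 3-aryl endo, i.e. cis to C4H2; 6-aryl exo, i.e. trans to C1)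
Conditions: TfOH (5 mol %), CH2Cl2 (0.02 M), −20 → 0 °C
Reagents that add atoms: none
Why: Acid-catalysed intramolecular oxa-Michael addition; the formally 5-endo closure is feasible because the protonated 4-hydroxybenzylidene lactone is a p-quinone-methide-type benzylic cation. The primary OH adds to the benzylic carbon, cis ring fusion (C6a) is the only possible junction, and C6 adopts the exo-aryl configuration because C–O formation is reversible and an endo,endo diaryl arrangement is disfavoured; the pivalate-deactivated benzylic lactone C–O bond (C3) does not ionise.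

Step 9
Reactants: 15
Product: 16 4-[(2S,3R,4R)-4-[(R)-hydroxy(4-hydroxy-3-methoxyphenyl)methyl]-3-(hydroxymethyl)oxolan-2-yl]-2-methoxyphenol
Conditions: LiAlH4 (5 equiv), THF, 0 °C → rt; Rochelle-salt work-up (no acid)
Reagents that add atoms: none
Why: Hydride reduction of the γ-lactone to the diol gives C9′H2OH and frees C7–OH without breaking the C7–O bond, so 7R is retained; the aryl pivalate is cleaved in the same operation and no stereocentre is touched. Acid is avoided on work-up because the product can cyclise to a furofuran.

**Compound list**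

1 | vanillin | COc1cc(C=O)ccc1O | starting material
2 | pivaloyl chloride | CC(C)(C)C(=O)Cl | starting material
3 | 4-formyl-2-methoxyphenyl pivalate | COc1cc(C=O)ccc1OC(=O)C(C)(C)C | intermediate
4 | methyl acrylate | C=CC(=O)OC | starting material
5 | (tert-butyldimethylsilyloxy)acetaldehyde | O=CCO[Si](C)(C)C(C)(C)C | starting material
6 | methyl 4-(TBS-oxy)-3-hydroxy-2-methylidenebutanoate (racemic) | C=C(C(=O)OC)C(O)CO[Si](C)(C)C(C)(C)C | intermediate
7 | acetic anhydride | CC(=O)OC(C)=O | starting material
8 | methyl 3-acetoxy-4-(TBS-oxy)-2-methylidenebutanoate (racemic) | C=C(C(=O)OC)C(OC(C)=O)CO[Si](C)(C)C(C)(C)C | intermediate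
9 | bis(pinacolato)diboron | CC1(C)OB(OC1(C)C)B1OC(C)(C)C(C)(C)O1 | starting material
10 | methyl (2E)-4-(TBS-oxy)-2-[(pinacolatoboryl)methyl]but-2-enoate | COC(=O)/C(CB1OC(C)(C)C(C)(C)O1)=C/CO[Si](C)(C)C(C)(C)C | intermediate
11 | (4R,5R)-4-(TBS-oxymethyl)-5-[3-methoxy-4-(pivaloyloxy)phenyl]-3-methylidenedihydrofuran-2(3H)-one | C=C1C(=O)O[C@@H](c2ccc(OC(=O)C(C)(C)C)c(OC)c2)[C@H]1CO[Si](C)(C)C(C)(C)C | intermediate
12 | 4-iodo-2-methoxyphenol | COc1cc(I)ccc1O | starting material
13 | (3E,4R,5R)-3-(4-hydroxy-3-methoxybenzylidene)-4-(TBS-oxymethyl)-5-[3-methoxy-4-(pivaloyloxy)phenyl]dihydrofuran-2(3H)-one | COc1cc(/C=C2/C(=O)O[C@@H](c3ccc(OC(=O)C(C)(C)C)c(OC)c3)[C@H]2CO[Si](C)(C)C(C)(C)C)ccc1O | intermediate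
14 | (3E,4R,5R)-3-(4-hydroxy-3-methoxybenzylidene)-4-(hydroxymethyl)-5-[3-methoxy-4-(pivaloyloxy)phenyl]dihydrofuran-2(3H)-one | COc1cc(/C=C2/C(=O)O[C@@H](c3ccc(OC(=O)C(C)(C)C)c(OC)c3)[C@H]2CO)ccc1O | intermediate
15 | (3R,3aR,6S,6aS)-6-(4-hydroxy-3-methoxyphenyl)-3-[3-methoxy-4-(pivaloyloxy)phenyl]tetrahydro-1H,3H-furo[3,4-c]furan-1-one | COc1cc([C@H]2OC[C@@H]3[C@H](c4ccc(OC(=O)C(C)(C)C)c(OC)c4)OC(=O)[C@H]23)ccc1O | intermediate
16 | 4-[(2S,3R,4R)-4-[(R)-hydroxy(4-hydroxy-3-methoxyphenyl)methyl]-3-(hydroxymethyl)oxolan-2-yl]-2-methoxyphenol | COc1cc([C@H]2OC[C@H]([C@@H](O)c3ccc(O)c(OC)c3)[C@@H]2CO)ccc1O | target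

**Totals**

- Total step count: 9.
- Longest linear sequence: 8 steps (steps 2–9, from methyl acrylate and aldehyde 5); step 1 is a one-step side branch.

**Three steps most likely to fail, with fallbacks**

1. Step 5 (proposed new method). Risks: slow addition of the ester-deactivated boronate, modest ee, or erosion of syn selectivity. Fallback (known chemistry, auxiliary control instead of catalyst control): exchange the pinacol of 10 for a camphor-derived chiral diol, run the uncatalysed thermal allylboration of 3 through the same chair, then lactonise with mild acid. This is an established reagent-controlled route to enantioenriched α-methylene-γ-butyrolactones; 11 can be recrystallised to upgrade ee.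

2. Step 8 (acid-catalysed 5-endo oxa-Michael). Risks: unfavourable equilibrium, C6 epimer mixtures, or translactonisation. Fallback (oxidative, kinetically controlled closure): 1,4-reduce the arylidene of 13 with Stryker's reagent, where protonation from the open face gives the all-cis α-(4-hydroxy-3-methoxybenzyl) lactone; desilylate; then treat with DDQ to generate a discrete p-quinone methide that the CH2OH traps irreversibly (5-exo-trig) to give 15.

3. Step 6 (Heck on a hindered cis-disubstituted methylene lactone with a free iodophenol). Risks: endocyclic double-bond isomer or phenol side reactions. Fallback (conjugate arylation instead of Heck): Rh(I)-catalysed 1,4-addition of 4-hydroxy-3-methoxyphenylboronic acid pinacol ester to 11 ([Rh(cod)OH]2, dioxane/H2O) gives the α-benzyl lactone directly, which then enters the desilylation and DDQ/quinone-methide closure of fallback 2, bypassing the arylidene altogether.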